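**Plan**
- Labels: ring A is the terminal 4-allyl-2-methoxyphenoxy ring, its carbons counted 1 to 6 from the carbon on the ether oxygen (methoxy on carbon 2, allyl on carbon 4); ring B is the central ring, whose carbon 1 carries the oxygen to ring A and whose carbon 6 carries the oxygen to ring C; ring C is the phenol ring.
- Retrosynthesis: the allyl group on carbon 4 of ring A is traced back to an ester. Ring A is then cut at the bond between its carbons 1 and 6 and at the bond between its carbons 3 and 4, giving an aryloxyacetone on the ring B oxygen and an enaminone made from ethyl pyruvate. The oxygen on carbon 1 of ring B goes back to a formyl group, and the diaryl ether between rings B and C to an Ullmann coupling.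
- Enabling feature: ring A hangs on the ring B oxygen through its carbon 1 and has oxygen on carbon 2 and carbon on carbon 4, so an O–CH2–CO–CH3 unit on that oxygen supplies carbons 1 to 3 and a three-carbon 1,3-dielectrophile supplies carbons 4 to 6.
- Forward: ring C (from eugenol) is iodinated, protected and joined to ring B (a salicylaldehyde); formyl becomes hydroxyl and then the acetonyl ether; ring A is annulated last and its ester is turned into the third allyl group.
- Stereochemistry: the target has no stereocentre and only terminal alkenes; the only selectivity to secure is the regiochemistry of ring A.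

Key step: step 7

Remark on the chemistry: 5-allyl-2-hydroxy-3-methoxybenzaldehyde is assumed to be a catalogue compound.

**Step 1**
Reactants: 1 eugenol
Product: 2 4-allyl-2-iodo-6-methoxyphenol (6-iodoeugenol)
Conditions: iodine (1.05 equiv), KI, NaHCO3, THF/H2O, 0 °C to rt
Reagents that add atoms: iodine, II
Why: Electrophilic aromatic iodination of the phenoxide goes to the only free position ortho to oxygen (the para position holds the allyl group), while iodine adds to an isolated terminal alkene only reversibly, so the side chain should stay intact.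

**Step 2**
Reactants: 2 6-iodoeugenol
Product: 3 5-allyl-1-iodo-3-methoxy-2-(methoxymethoxy)benzene
Conditions: NaH, THF/DMF, 0 °C; MOMCl, 0 °C to rt
Reagents that add atoms: chloromethyl methyl ether (MOMCl), COCCl
Why: Williamson-type O-alkylation of the sodium phenoxide installs a methoxymethyl acetal that withstands base, peracid, ethoxide, hydride and Grignard reagents and is removed by dilute acid at the end.

**Step 3**
Reactants: 3 MOM-protected 6-iodoeugenol + 4 5-allyl-2-hydroxy-3-methoxybenzaldehyde
Product: 5 5-allyl-2-[5-allyl-3-methoxy-2-(methoxymethoxy)phenoxy]-3-methoxybenzaldehyde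
Conditions: CuI (10 mol%), picolinic acid (20 mol%), K3PO4 (2 equiv), DMSO, 90 °C
Reagents that add atoms: none
Why: Ullmann-type diaryl ether synthesis under monovalent copper catalysis, using a ligand system known to couple 2,6-disubstituted phenols with ortho-substituted aryl iodides; phosphate in DMSO is too weak a base to attack the aldehyde or shift the allyl double bonds.

**Step 4**
Reactants: 5 diaryl ether aldehyde
Product: 7 5-allyl-2-[5-allyl-3-methoxy-2-(methoxymethoxy)phenoxy]-3-methoxyphenol, via aryl formate 6 (not isolated)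
Conditions: mCPBA (1.1 equiv), CH2Cl2, 0 °C; aqueous Na2S2O3/NaHCO3 wash; then K2CO3 (0.2 equiv), MeOH, rt
Reagents that add atoms: meta-chloroperoxybenzoic acid (mCPBA), OOC(=O)c1cccc(Cl)c1
Why: Baeyer–Villiger (Dakin-type) oxidation in which the aryl group, supported by the ortho aryloxy donor, migrates in the tetrahedral peracid adduct to give formate 6, which is methanolysed to the phenol; at 0 °C with a slight excess of peracid the aldehyde should be consumed before the monosubstituted alkenes are epoxidised.

**Step 5**
Reactants: 7 ring B–ring C phenol + 8 chloroacetone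
Product: 9 1-{5-allyl-2-[5-allyl-3-methoxy-2-(methoxymethoxy)phenoxy]-3-methoxyphenoxy}propan-2-one
Conditions: K2CO3, KI (cat.), acetone, reflux
Reagents that add atoms: none
Why: Williamson ether synthesis of the phenoxide with the α-chloro ketone, accelerated by in situ halide exchange (Finkelstein), is the standard route to aryloxyacetones.

**Step 6**
Reactants: 10 ethyl pyruvate
Product: 11 ethyl (E)-4-(dimethylamino)-2-oxobut-3-enoate
Conditions: DMF-DMA (1.1 equiv), CH2Cl2, rt
Reagents that add atoms: N,N-dimethylformamide dimethyl acetal (DMF-DMA), COC(OC)N(C)C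
Why: Condensation of the acidic pyruvate methyl group with the amide acetal gives the push–pull enaminone as the thermodynamically preferred (E) isomer, a known preparation of this building block.

**Step 7**
Reactants: 9 aryloxyacetone + 11 enaminone
Product: 14 ethyl 4-{5-allyl-2-[5-allyl-3-methoxy-2-(methoxymethoxy)phenoxy]-3-methoxyphenoxy}-3-hydroxybenzoate, via enedione adduct 12 (not isolated), via cyclic aldol 13 (not isolated)
Conditions: 11 (1.3 equiv), NaOEt (2.5 equiv), EtOH, 0 °C to rt, then 60 °C; AcOH quench
Reagents that add atoms: none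
Why: Proposed new method: ethoxide forms the aryloxy-stabilised enolate of 9, whose methylene is several pK units more acidic than the methyl group, and this carbon (the future carbon 1 of ring A) adds to the β-carbon of the vinylogous amide 11 (the future carbon 6) and expels dimethylamine to give enedione 12. Once the alkene of 12 has equilibrated through its dienolate, the methyl enolate (future carbon 3) attacks the ketone carbonyl next to the ester (future carbon 4) in a 6-(enolendo)-exo-trig aldol closure to 13, and loss of water followed by enolisation makes ring A aromatic. The closest known reaction type is the base-mediated (3+3) Michael–aldol benzannulation of methyl or benzyl ketones with β-aminovinyl ketones, β-alkoxy enones or ynones to phenols, which has not been shown for an α-aryloxy ketone paired with the enaminone of an α-keto ester. No stereocentre persists, since the saturated centres of 12 and 13 vanish on aromatisation. The step needs the oxygen-bearing carbon to be the Michael donor and the methyl carbon the aldol donor: the acidity difference secures the first, and the lack of α-hydrogens on the keto ester side leaves a single aldol direction, which places the ester on carbon 4 para to the aryloxy group and the hydroxyl on carbon 2. Ethoxide matches the ethyl ester, so ester exchange is degenerate, and the MOM acetal, the diaryl ethers and the allyl groups are inert to it.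

**Step 8**
Reactants: 14 ring A phenol ester
Product: 15 ethyl 4-{5-allyl-2-[5-allyl-3-methoxy-2-(methoxymethoxy)phenoxy]-3-methoxyphenoxy}-3-methoxybenzoate
Conditions: MeI, K2CO3, DMF, rt
Reagents that add atoms: iodomethane, CI
Why: Williamson O-methylation of the only free phenol, the ring C oxygen remaining masked as its MOM ether.

**Step 9**
Reactants: 15 methyl ether ester
Product: 16 (4-{5-allyl-2-[5-allyl-3-methoxy-2-(methoxymethoxy)phenoxy]-3-methoxyphenoxy}-3-methoxyphenyl)methanol
Conditions: LiAlH4, THF, 0 °C; aqueous NaOH work-up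
Reagents that add atoms: none
Why: LiAlH4 reduction of the aryl ester to the benzylic alcohol; aryl ethers, the MOM acetal and isolated alkenes are inert to the hydride.

**Step 10**
Reactants: 16 benzylic alcohol
Product: 17 5-allyl-1-[4-(bromomethyl)-2-methoxyphenoxy]-2-[5-allyl-3-methoxy-2-(methoxymethoxy)phenoxy]-3-methoxybenzene
Conditions: CBr4, PPh3, CH2Cl2, 0 °C
Reagents that add atoms: carbon tetrabromide, BrC(Br)(Br)Br
Why: Appel reaction, in which the alkoxyphosphonium salt is displaced by bromide at the primary benzylic carbon under nearly neutral conditions that the MOM acetal tolerates.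

**Step 11**
Reactants: 17 benzylic bromide
Product: 18 5-allyl-1-(4-allyl-2-methoxyphenoxy)-2-[5-allyl-3-methoxy-2-(methoxymethoxy)phenoxy]-3-methoxybenzene
Conditions: CH2=CHMgBr (2 equiv), CuI (10 mol%), THF, −20 °C to rt
Reagents that add atoms: vinylmagnesium bromide, C=C[Mg]Br
Why: Copper-catalysed cross-coupling of a benzylic bromide with a vinyl Grignard reagent, after transmetalation of the vinyl group to copper, is the standard construction of allylarenes, with substitution at the benzylic carbon favoured at low temperature.

**Step 12**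
Reactants: 18 MOM-protected triaryl ether
Product: 19 4-allyl-2-[4-allyl-2-(4-allyl-2-methoxyphenoxy)-6-methoxyphenoxy]-6-methoxyphenol (CNP0153774.0)
Conditions: HCl (conc., 3 equiv), MeOH, 45 °C
Reagents that add atoms: none
Why: Acid-catalysed acetal exchange removes the MOM group as dimethoxymethane under conditions too mild to hydrate or shift the terminal alkenes or to cleave methyl and diaryl ethers.

**Compound list**
1 | eugenol (4-allyl-2-methoxyphenol) | C=CCc1ccc(O)c(OC)c1 | starting material
2 | 4-allyl-2-iodo-6-methoxyphenol (6-iodoeugenol) | C=CCc1cc(I)c(O)c(OC)c1 | intermediate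
3 | 5-allyl-1-iodo-3-methoxy-2-(methoxymethoxy)benzene | C=CCc1cc(I)c(OCOC)c(OC)c1 | intermediate
4 | 5-allyl-2-hydroxy-3-methoxybenzaldehyde | O=Cc1cc(CC=C)cc(OC)c1O | starting material
5 | 5-allyl-2-[5-allyl-3-methoxy-2-(methoxymethoxy)phenoxy]-3-methoxybenzaldehyde | O=Cc1cc(CC=C)cc(OC)c1Oc1cc(CC=C)cc(OC)c1OCOC | intermediate
6 | 5-allyl-2-[5-allyl-3-methoxy-2-(methoxymethoxy)phenoxy]-3-methoxyphenyl formate (formed in the flask) | O=COc1cc(CC=C)cc(OC)c1Oc1cc(CC=C)cc(OC)c1OCOC | intermediate
7 | 5-allyl-2-[5-allyl-3-methoxy-2-(methoxymethoxy)phenoxy]-3-methoxyphenol | Oc1cc(CC=C)cc(OC)c1Oc1cc(CC=C)cc(OC)c1OCOC | intermediate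
8 | chloroacetone | CC(=O)CCl | starting material
9 | 1-{5-allyl-2-[5-allyl-3-methoxy-2-(methoxymethoxy)phenoxy]-3-methoxyphenoxy}propan-2-one | CC(=O)COc1cc(CC=C)cc(OC)c1Oc1cc(CC=C)cc(OC)c1OCOC | intermediate
10 | ethyl pyruvate | CCOC(=O)C(C)=O | starting material
11 | ethyl (E)-4-(dimethylamino)-2-oxobut-3-enoate | CCOC(=O)C(=O)/C=C/N(C)C | intermediate
12 | ethyl (E)-5-{5-allyl-2-[5-allyl-3-methoxy-2-(methoxymethoxy)phenoxy]-3-methoxyphenoxy}-2,6-dioxohept-3-enoate (racemic at carbon 5, formed in the flask) | CCOC(=O)C(=O)/C=C/C(Oc1cc(CC=C)cc(OC)c1Oc1cc(CC=C)cc(OC)c1OCOC)C(C)=O | intermediate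
13 | ethyl 4-{5-allyl-2-[5-allyl-3-methoxy-2-(methoxymethoxy)phenoxy]-3-methoxyphenoxy}-1-hydroxy-5-oxocyclohex-2-ene-1-carboxylate (mixture of diastereomers, formed in the flask) | CCOC(=O)C1(O)C=CC(Oc2cc(CC=C)cc(OC)c2Oc2cc(CC=C)cc(OC)c2OCOC)C(=O)C1 | intermediate
14 | ethyl 4-{5-allyl-2-[5-allyl-3-methoxy-2-(methoxymethoxy)phenoxy]-3-methoxyphenoxy}-3-hydroxybenzoate | CCOC(=O)c1ccc(Oc2cc(CC=C)cc(OC)c2Oc2cc(CC=C)cc(OC)c2OCOC)c(O)c1 | intermediate
15 | ethyl 4-{5-allyl-2-[5-allyl-3-methoxy-2-(methoxymethoxy)phenoxy]-3-methoxyphenoxy}-3-methoxybenzoate | CCOC(=O)c1ccc(Oc2cc(CC=C)cc(OC)c2Oc2cc(CC=C)cc(OC)c2OCOC)c(OC)c1 | intermediate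
16 | (4-{5-allyl-2-[5-allyl-3-methoxy-2-(methoxymethoxy)phenoxy]-3-methoxyphenoxy}-3-methoxyphenyl)methanol | OCc1ccc(Oc2cc(CC=C)cc(OC)c2Oc2cc(CC=C)cc(OC)c2OCOC)c(OC)c1 | intermediate
17 | 5-allyl-1-[4-(bromomethyl)-2-methoxyphenoxy]-2-[5-allyl-3-methoxy-2-(methoxymethoxy)phenoxy]-3-methoxybenzene | BrCc1ccc(Oc2cc(CC=C)cc(OC)c2Oc2cc(CC=C)cc(OC)c2OCOC)c(OC)c1 | intermediate
18 | 5-allyl-1-(4-allyl-2-methoxyphenoxy)-2-[5-allyl-3-methoxy-2-(methoxymethoxy)phenoxy]-3-methoxybenzene | C=CCc1ccc(Oc2cc(CC=C)cc(OC)c2Oc2cc(CC=C)cc(OC)c2OCOC)c(OC)c1 | intermediate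
19 | 4-allyl-2-[4-allyl-2-(4-allyl-2-methoxyphenoxy)-6-methoxyphenoxy]-6-methoxyphenol | C=CCc1ccc(Oc2cc(CC=C)cc(OC)c2Oc2cc(CC=C)cc(OC)c2O)c(OC)c1 | target

**Step count**
Total: 12 steps. Longest linear sequence: 11 steps (steps 1–5 and 7–12, from eugenol); step 6 is a one-step side branch.

**Steps most likely to fail**

Step 7. The ketone may enolise toward the methyl side and add through the methyl carbon first, which would put the ester ortho to the aryloxy group. The enolate may also acylate at the activated ester carbonyl instead of adding to the β-carbon. A third possibility is that the reaction rests at the doubly stabilised dienolate of 12 and the aldol closure does not follow. The fallback uses known chemistry and attaches ring A ready-made. It sets out from phenol 7: nucleophilic aromatic substitution on commercial 4-fluoro-3-methoxybenzaldehyde (COc1cc(C=O)ccc1F; K2CO3, DMF, 100 °C), whose fluoride is activated by the para formyl group, should give 4-{5-allyl-2-[5-allyl-3-methoxy-2-(methoxymethoxy)phenoxy]-3-methoxyphenoxy}-3-methoxybenzaldehyde F1. Reduction with NaBH4 in MeOH at 0 °C should then give benzylic alcohol 16, where the route is rejoined before step 10.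

Step 3. C–O bond formation may be too slow, because the phenoxide of 4 is flanked on both sides and held by the neighbouring formyl group, and the iodide carries an ortho alkoxy group. Prolonged heating would then let protodeiodination of 3 and migration of the allyl double bonds into conjugation gain ground. The fallback replaces the halide electrophile by an oxidative coupling of two nucleophiles at room temperature (Chan–Lam). It sets out from iodide 3: iodine–magnesium exchange (i-PrMgCl·LiCl, THF, −20 °C) should give [5-allyl-3-methoxy-2-(methoxymethoxy)phenyl]magnesium chloride F2. Trapping with B(OMe)3 gives dimethyl [5-allyl-3-methoxy-2-(methoxymethoxy)phenyl]boronate F3, and aqueous NH4Cl work-up gives [5-allyl-3-methoxy-2-(methoxymethoxy)phenyl]boronic acid F4. Coupling of F4 with phenol 4 (Cu(OAc)2 (20 mol%), pyridine, 4 Å molecular sieves, CH2Cl2, open to air, rt) should deliver aldehyde 5, where the route is rejoined.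

Step 4. If aryl migration is slow, the peracid may begin to epoxidise the two terminal alkenes, and hydride migration may divert material to the benzoic acid. The fallback introduces the oxygen on carbon 1 of ring B through a carbon–boron bond oxidised by alkaline H2O2, a nucleophilic peroxide that leaves alkenes alone. It sets out from eugenol 1 and iodide 3. Bromination of 1 with Br2 (2 equiv, CH2Cl2, 0 °C) gives 2-bromo-4-(2,3-dibromopropyl)-6-methoxyphenol F5, and Zn dust in AcOH restores the alkene to give 4-allyl-2-bromo-6-methoxyphenol F6. Coupling of F6 with 3 under the conditions of step 3, where the C–I bond should react in preference to the C–Br bond ortho to the phenoxide, gives 5-allyl-1-bromo-2-[5-allyl-3-methoxy-2-(methoxymethoxy)phenoxy]-3-methoxybenzene F7. Bromine–lithium exchange (n-BuLi, THF, −78 °C) gives {5-allyl-2-[5-allyl-3-methoxy-2-(methoxymethoxy)phenoxy]-3-methoxyphenyl}lithium F8, and B(OMe)3 converts it into dimethyl {5-allyl-2-[5-allyl-3-methoxy-2-(methoxymethoxy)phenoxy]-3-methoxyphenyl}boronate F9. Oxidation with NaOH/H2O2 at 0 °C should give phenol 7, where the route is rejoined before step 5.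

**Further compounds**
F1 | step 7 | 4-{5-allyl-2-[5-allyl-3-methoxy-2-(methoxymethoxy)phenoxy]-3-methoxyphenoxy}-3-methoxybenzaldehyde | O=Cc1ccc(Oc2cc(CC=C)cc(OC)c2Oc2cc(CC=C)cc(OC)c2OCOC)c(OC)c1
F2 | step 3 | [5-allyl-3-methoxy-2-(methoxymethoxy)phenyl]magnesium chloride | C=CCc1cc([Mg]Cl)c(OCOC)c(OC)c1
F3 | step 3 | dimethyl [5-allyl-3-methoxy-2-(methoxymethoxy)phenyl]boronate | C=CCc1cc(B(OC)OC)c(OCOC)c(OC)c1
F4 | step 3 | [5-allyl-3-methoxy-2-(methoxymethoxy)phenyl]boronic acid | C=CCc1cc(B(O)O)c(OCOC)c(OC)c1
F5 | step 4 | 2-bromo-4-(2,3-dibromopropyl)-6-methoxyphenol (racemic) | BrCC(Br)Cc1cc(Br)c(O)c(OC)c1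
F6 | step 4 | 4-allyl-2-bromo-6-methoxyphenol | C=CCc1cc(Br)c(O)c(OC)c1
F7 | step 4 | 5-allyl-1-bromo-2-[5-allyl-3-methoxy-2-(methoxymethoxy)phenoxy]-3-methoxybenzene | Brc1cc(CC=C)cc(OC)c1Oc1cc(CC=C)cc(OC)c1OCOC
F8 | step 4 | {5-allyl-2-[5-allyl-3-methoxy-2-(methoxymethoxy)phenoxy]-3-methoxyphenyl}lithium | [Li]c1cc(CC=C)cc(OC)c1Oc1cc(CC=C)cc(OC)c1OCOC
F9 | step 4 | dimethyl {5-allyl-2-[5-allyl-3-methoxy-2-(methoxymethoxy)phenoxy]-3-methoxyphenyl}boronate | COB(OC)c1cc(CC=C)cc(OC)c1Oc1cc(CC=C)cc(OC)c1OCOC
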